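At 80 min I must say what stands in this flask, and my readings stop at 60.0 min.

| flask | G | J | E | remark | time |
|---|---|---|---|---|---|
| green | 0.30 M | 0.30 M | 0.90 M | the very flask that is asked about, followed so far |  |
| flask | 0.30 M | 0.30 M | 0.900 M |  | 80 min |
green run (percent of the G and J together charged): time / min: L / % = 4.00: 40.8; 12.0: 59.8; 25.0: 68.4; 40.0: 74.0; 50.0: 74.3; 60.0: 75.6

(scatter of a reading: 0.5 percentage points)
- ash: at 80 min add G, 50.0 % of the amount charged, then wait 40 min
- elm: change nothing and wait 40 min more
- alder: at 80 min take out 90 % of the L then present, then wait 40 min
- E is single-handed; G and J are mirror images of each other, charged as a racemate, each of them at the stated concentration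
- L that was removed still counts
- steps under discussion: E + G -> L; G <-> J; E <-> Q; E + J -> X; 2 E -> D; E -> Z
- additions bring no volume worth counting
- the handed part of E does not stay in what it makes, so the products of the two hands are mirror images too
* L, in percent of the G and J together first charged, at 80 min
* the remedy with the largest gain of L, or "none" below 2 percentage points (ash / elm / alder / none)
* L present, with what was taken out counted in, in percent of the G and J together first charged, after ash
* L present, with what was taken out counted in, in percent of the G and J together first charged, after alder

I bracket L at 80 min. No listed step takes L away, so the last reading less two scatters bounds it from below, at 74.6 %. The climb slows, running far faster at the start than between the last readings, so carrying that late slope straight on bounds it from above, at 77.2 %.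

For ash the bracket stays wide: the gain lies between nothing and the added 25.0 % of the charge, with the mark of 2 percentage points inside. What narrows it is the return on E, the L made per E charged, which I keep as 50.4 % from the last reading. If E is the limiting reagent, I price any later gain as this return times the E still live; the return is an average over the run, so the price is rough. One run cannot tell me how much E is live.

The forecast says 75.8 %, inside my bracket, with ash best, 90 % after ash and 76 % after alder, since added G “should mostly become L”.

The flask gives 77.2 %, at the top of the bracket, and none: ash reaches 78.5 %, a gain of 1.3 points, and alder 78.1 %, a gain of 0.91 points.

    E + G → L (k = 0.0490 /M/s)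
    G ⇌ J (k = 0.0400 /s)
    E ⇌ Q (K = 4.10, k = 0.0420 /s)
    E + J → X (k = 0.00440 /M/s)
    2 E → D (k = 0.0290 /M/s)
    E → Z (k = 2.00 × 10⁻⁵ /s)

By 8.00 min E stood at 3.83 % of its charge, L at 53.2 %, and the step to D had 91 % of its turnover behind it. At 80.0 min G keeps 16 % of its charge while E keeps 0.19 %. Counting Q with E, the average return prices what is live at 0.772 % of the charge, and elm gives 0.91 points.

In the neighbour flask with 2.2 M of E, the kept return gives a reach of 185 % of the G and J charged, past the whole charge, so on that price E should outlast G and J. That flask gives 89.7 % L and 9.13 % X, with 1.2 % of G and 0.56 % of E left, and its return of 24.5 % is lower than the kept one.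

All runs are simulated with constants of no real substance.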